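## Analysis of the target

Target 30 is a sesquilignan built on a cis-fused 3,7-dioxabicyclo[3.3.0]octane. Ring A (O1, C7, C8, C8', C9') carries a 4-hydroxy-3-methoxyphenyl group at C7. Ring B (O2, C7', C8', C8, C9) carries at C7' a 3,5-dimethoxyphenyl ring (ring S) whose O4' is etherified with C8'' of a 1-(4-hydroxy-3,5-dimethoxyphenyl)propane-1,3-diol unit (C7''–C9''). The SMILES decodes as 7R,8S,7'S,8'S,7''R,8''R. H8 and H8' are syn (cis fusion) and H7 is anti to H8 (aryl on C7 exo), but H7' is syn to H8' (ring S endo, on the concave face). The core is therefore of the unsymmetrical epi type, and the remote side chain is threo (O7'' and O8'' syn in the zigzag drawing). The benzylic ether carbons C7 and C7' ionise in acid, which would turn the endo aryl at C7' into the more stable exo epimer; C7''–OH is a benzylic alcohol para to a free phenol, and both phenols are easily oxidised. The hard parts are the kinetically defined endo centre C7' in a bis-benzylic bicycle, four contiguous ring stereocentres in the absolute sense, a threo aryl ether at a phenol oxygen flanked by two methoxy groups, and an end game without acid. The feature the route exploits: C8' carries both C7' and C9', so C7'–C8'–C9' is the skeleton of an aroylacetic ester, with C9 on the neighbouring C8. Ring B in its enol ether form (O2–C7'=C8'–C8–C9) is thus the Cloke–Wilson ring-expansion isomer of a cyclopropane C8'–C8–C9 that bears the C7' aroyl group and is fused to the lactone form of ring A. One syn hydrogenation of that C7'=C8' bond from the convex face gives the syn array H7'/H8'/H8, which is the endo placement of ring S.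

## Retrosynthetic reasoning

30 to 29: only Si–O bonds are cut. Two aryl and two alkyl silyl ethers are chosen so that a single buffered fluoride treatment ends the synthesis without acid.

29 to 27 to 26: ring A is opened at O1–C9' and C9' is raised to the lactone level. Forward, lactone 26 is reduced to diol 27, and the primary C9' hydroxyl is activated and displaced by the C7 hydroxyl. The C7–O bond is never broken, so C7 is retained, and the carbonyl at C9' is kept this long because it is what activates the earlier steps.

26 to 25: the two hydrogens at C7' and C8' are removed to give the enol ether lactone 25. Forward, one syn hydrogenation from the convex face must set C7' and C8' together and place ring S endo.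

25 to 23 (key disconnection): the O2–C9 bond is cut and C9 is reconnected to C8'. This turns ring B into a cyclopropane (C8', C8, C9) that carries the aroyl group at C8' and is fused to lactone ring A. Forward, a nucleophile-catalysed Cloke–Wilson ring expansion must open the strained ring at C9 and close ring B through the ketone oxygen. The cut is made here because it removes a whole ring and exposes a 1,3-dicarbonyl compound.

23 to 22: the cyclopropane bonds C8'–C8 and C8'–C9 are cut, giving the allyl β-keto ester 22. Forward, an oxidative radical cyclisation adds the dicarbonyl carbon across the vinyl group, and the single stereocentre of 22 (C7) must control C8 and C8'.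

22 to 19 and 7: the C7'–C8' bond is cut (crossed Claisen condensation). This separates the route into acid 19, which holds ring S with the complete side chain, and the enantiopure allylic acetate 7, which holds the guaiacyl ring and C7.

7 to 5 to 3 to 1: acetate 7 comes from lipase resolution of racemic carbinol 5, made from silylated vanillin 3 (from 1 and 2) and vinyl nucleophile 4; acyl donor 6 supplies the two carbons that become C8' and C9'.

19 to 17 to 15 to 14 to 12 and 9: the C7''–C8'' bond is cut by an auxiliary-controlled syn aldol between glycolate imide 12 and aldehyde 9 (from 8 and 2), which sets both side-chain centres. Silylation (16) and ester cleavage (18) follow the reductive removal of the auxiliary. Imide 12 comes from 10 and 11 by cutting the O4'–CH2 bond, so the hindered aryl ether is made by substitution at a primary carbon at the very start.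

## Alternatives that were turned down

Alternative 1: the textbook biomimetic route. Disconnection: C8–C8' together with both benzylic C–O bonds, then O4'–C8''. Forward key step: one-electron oxidation of a guaiacyl and a syringyl C6–C3 allylic alcohol, 8–8' radical cross-coupling to a bis-quinone methide, and double 5-exo trapping by the two primary hydroxyls to give exo,exo furofuran A1. A second phenoxy radical coupling would then attach the side chain. Turned down because it gives A1 as a racemate within a statistical mixture of homo- and cross-dimers. The cyclisation is under thermodynamic control, so ring S ends up exo, the wrong epimer at C7'. Acid epimerisation cannot distinguish C7 from C7', and the radical formation of O4'–C8'' controls neither the threo relation nor the absolute configuration. It is very short but sets none of the six stereocentres.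

Alternative 2: carbenoid C–H insertion. Disconnection: the C7'–C8' bond. Forward key step: 1,5 C–H insertion of the dirhodium carbenoid from diazolactone A2 into the benzylic C–H of its CH2–O–CH2–aryl ether, which would give 26 directly with ring S endo. Turned down on three counts. A2 needs a longer path: a trans-disubstituted lactone, an ether made from the benzylic alcohol of the ring S fragment, and a diazo transfer. The carbenoid must pick one benzylic C–H in a substrate that offers several other C–H bonds activated by oxygen (C7''–H, C9''–H, five methoxy groups) and three electron-rich arenes open to cycloaddition. The endo outcome rests on a fine transition-state preference and not on a structural constraint such as the cis fusion used in step 13.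

Alternative 3: late etherification. Disconnection: O4'–C8'' as the last skeletal bond. Forward key step: Mitsunobu etherification of the mono-protected epi-furofuran phenol A3 with the erythro alcohol A4, with inversion at C8''. Turned down because the phenol oxygen is flanked by two methoxy groups, and the carbinol lies between a silyloxy benzylic carbon and a silyloxymethyl group, so elimination and non-conversion are the expected course. The riskiest bond formation would fall at the end, on the most valuable intermediate. The two phenols of the core would have to be told apart. The usual detour (α-halo ketone alkylation, reduction) adds late steps in the presence of the acid-labile endo centre. In the chosen route the same bond is made on 10 by substitution at a primary carbon.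

Key step: step 12

Remarks. Assumption: imide 11 is taken as a catalogue compound. Abbreviations: TIPS = triisopropylsilyl, TBS = tert-butyldimethylsilyl; ArG = 3-methoxy-4-(triisopropylsilyloxy)phenyl; ArT = 3,5-dimethoxy-4-(triisopropylsilyloxy)phenyl; ArS = 3,5-dimethoxy-4-{[(1R,2R)-1,3-bis(tert-butyldimethylsilyloxy)-1-ArT-propan-2-yl]oxy}phenyl.

## Route

Step 1
Reactants: 1 vanillin; 2 chlorotriisopropylsilane
Product: 3 3-methoxy-4-(triisopropylsilyloxy)benzaldehyde
Conditions: imidazole, DMF, 25 °C
Reagents that add atoms: chlorotriisopropylsilane (2), CC(C)[Si](Cl)(C(C)C)C(C)C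
Why: Imidazole-promoted silylation of the phenol; the bulky aryl TIPS ether should survive the organometallic, enolate, halide and hydride steps and fall to fluoride at the end.

Step 2
Reactants: 3 3-methoxy-4-(triisopropylsilyloxy)benzaldehyde; 4 vinylmagnesium bromide
Product: 5 racemic 1-ArG-prop-2-en-1-ol
Conditions: CH2=CHMgBr, THF, −78 to 0 °C; aq NH4Cl
Reagents that add atoms: vinylmagnesium bromide (4), C=C[Mg]Br
Why: 1,2-Addition of a Grignard reagent to the aldehyde gives the aryl vinyl carbinol; its stereocentre (later C7) is resolved in step 3.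

Step 3
Reactants: 5 racemic 1-ArG-prop-2-en-1-ol; 6 vinyl acetate
Product: 7 (1R)-1-ArG-prop-2-en-1-yl acetate
Conditions: Candida antarctica lipase B on acrylic resin (Novozym 435), vinyl acetate, tBuOMe, 30 °C, stopped near half conversion; chromatography on Et3N-deactivated silica
Reagents that add atoms: vinyl acetate (6), CC(=O)OC=C
Why: Lipase-catalysed enantioselective transesterification (kinetic resolution): by the empirical rule for lipases and secondary alcohols (aryl large, vinyl medium) the R enantiomer of 5 is acylated while the S enantiomer stays as the alcohol and is separated, so at most half of 5 is used; the acetate is itself the nucleophile of step 10.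

Step 4
Reactants: 8 syringaldehyde; 2 chlorotriisopropylsilane
Product: 9 3,5-dimethoxy-4-(triisopropylsilyloxy)benzaldehyde
Conditions: imidazole, DMAP (cat.), DMF, 50 °C
Reagents that add atoms: chlorotriisopropylsilane (2), CC(C)[Si](Cl)(C(C)C)C(C)C
Why: Phenol silylation as in step 1; the two flanking methoxy groups slow it, hence DMAP and gentle warming.

Step 5
Reactants: 10 methyl syringate; 11 (4S)-4-benzyl-3-(chloroacetyl)-1,3-oxazolidin-2-one
Product: 12 methyl 4-{2-[(4S)-4-benzyl-2-oxo-1,3-oxazolidin-3-yl]-2-oxoethoxy}-3,5-dimethoxybenzoate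
Conditions: K2CO3, NaI (cat.), acetone, 45 °C
Reagents that add atoms: none
Why: Williamson ether synthesis with Finkelstein activation: the phenoxide of 10 displaces halide from the primary α-halo imide, so the hindered O4'–C8'' bond is formed at a primary carbon at the start of the branch.

Step 6
Reactants: 12 glycolate imide; 9 3,5-dimethoxy-4-(triisopropylsilyloxy)benzaldehyde
Product: 14 methyl 4-{[(2S,3R)-1-[(4S)-4-benzyl-2-oxo-1,3-oxazolidin-3-yl]-3-hydroxy-1-oxo-3-ArT-propan-2-yl]oxy}-3,5-dimethoxybenzoate, via dibutylboron Z-enolate 13 (not isolated)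
Conditions: nBu2BOTf, iPr2NEt, CH2Cl2, −78 to 0 °C; then 9, −78 to 0 °C; pH 7 buffer, MeOH, H2O2, 0 °C
Reagents that add atoms: none
Why: Evans syn aldol reaction: the Z boron enolate reacts through a closed chair transition state on the face away from the benzyl group of the (S)-auxiliary, which sets C8'' and C7'' together as the syn (threo) pair in the absolute sense of 30 (2S,3R in the adduct).

Step 7
Reactants: 14 syn aldol adduct
Product: 15 methyl 4-{[(1R,2R)-1,3-dihydroxy-1-ArT-propan-2-yl]oxy}-3,5-dimethoxybenzoate
Conditions: NaBH4, THF/H2O 4:1, 0 to 25 °C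
Reagents that add atoms: none
Why: Borohydride reduction cleaves the activated N-acyl oxazolidinone to the primary alcohol and leaves the electron-rich methyl benzoate; both stereocentres are untouched (C8'' is named R only because the substituent priorities change).

Step 8
Reactants: 15 diol; 16 tert-butyldimethylsilyl trifluoromethanesulfonate
Product: 17 methyl 4-{[(1R,2R)-1,3-bis(tert-butyldimethylsilyloxy)-1-ArT-propan-2-yl]oxy}-3,5-dimethoxybenzoate
Conditions: TBSOTf, 2,6-lutidine, CH2Cl2, −20 to 0 °C
Reagents that add atoms: tert-butyldimethylsilyl trifluoromethanesulfonate (16), CC(C)(C)[Si](C)(C)OS(=O)(=O)C(F)(F)F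
Why: Silyl triflate/lutidine silylation of the primary and the hindered benzylic hydroxyl; all four hydroxyl protecting groups of the route are then fluoride-labile.

Step 9
Reactants: 17 methyl ester; 18 trimethyltin hydroxide
Product: 19 4-{[(1R,2R)-1,3-bis(tert-butyldimethylsilyloxy)-1-ArT-propan-2-yl]oxy}-3,5-dimethoxybenzoic acid
Conditions: Me3SnOH, 1,2-dichloroethane, 80 °C; aq KHSO4 wash
Reagents that add atoms: trimethyltin hydroxide (18), C[Sn](C)(C)O
Why: Trimethyltin hydroxide-mediated ester hydrolysis, chosen because aqueous hydroxide would attack the aryl silyl ether; no stereocentre is involved.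

Step 10
Reactants: 19 benzoic acid; 7 (1R)-1-ArG-prop-2-en-1-yl acetate
Product: 22 (1R)-1-ArG-prop-2-en-1-yl 3-ArS-3-oxopropanoate, via acid chloride of 19 20 (not isolated), via lithium enolate of 7 21 (not isolated)
Conditions: 1-chloro-N,N,2-trimethylprop-1-en-1-amine, CH2Cl2, 0 to 25 °C, evaporate; separately 7 (2.3 equiv), LiN(iPr)2 (2.3 equiv), THF, −78 °C; add 20, −78 °C; AcOH quench at −78 °C
Reagents that add atoms: none
Why: Crossed Claisen condensation (C-acylation of an ester enolate by an acid chloride): the neutral chloro-enamine gives 20 without HCl, enolate 21 is acylated at −78 °C and a second equivalent deprotonates the product; the allylic stereocentre is not involved, and the low temperature should suppress Ireland–Claisen rearrangement of 21.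

Step 11
Reactants: 22 allyl β-keto ester
Product: 23 (1S,4R,5R)-4-ArG-1-(ArS-carbonyl)-3-oxabicyclo[3.1.0]hexan-2-one
Conditions: Mn(OAc)3·2H2O (2.2 equiv), Cu(OAc)2·H2O (1 equiv), KOAc, degassed AcOH, 25 °C
Reagents that add atoms: none
Why: Oxidative free-radical cyclisation of an allyl β-keto ester (intramolecular cyclopropanation): trivalent manganese generates the dicarbonyl α-radical, 5-exo-trig closure onto the vinyl group forms C8'–C8 with the aryl group pseudo-equatorial (aryl trans to the new CH2 radical), and divalent copper oxidises the primary radical so that the enol carbon closes the necessarily cis-fused three-membered ring; C7 thereby fixes C8 and C8'.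

Step 12
Reactants: 23 aroyl cyclopropane lactone
Product: 25 (3R,3aS)-3-ArG-6-ArS-3a,4-dihydro-1H,3H-furo[3,4-c]furan-1-one (C7'=C8' enol ether), via iodomethyl lactone enolate 24 (not isolated)
Conditions: NaI (0.5 equiv), DMF, 70 °C
Reagents that add atoms: none
Why: Iodide attacks the unsubstituted cyclopropane carbon C9 of 23 in an SN2 homoconjugate addition, cleaving C8'–C9 and releasing the strain of the bicyclo[3.1.0] system into the doubly stabilised β-keto lactone enolate 24. The enolate oxygen of the aroyl group then displaces iodide at C9 and forms O2–C9, which closes ring B in a 5-exo-tet mode (O-alkylation through the in-plane lone pair) and regenerates iodide. The closest known reaction type is the halide- or amine-catalysed Cloke–Wilson rearrangement of 1-acylcyclopropane-1-carboxylic esters to 4,5-dihydrofuran-3-carboxylates. Re-closure at carbon (3-exo-tet) only returns 23, so the reversible manifold should drain to 25, the thermodynamic sink (loss of ring strain, gain of an aryl-conjugated vinylogous carbonate). Closure through the lactone carbonyl oxygen is excluded because it would give a bridged ketene acetal. No new stereocentre is formed: C7 and C8 are carried over unchanged, C8' becomes trigonal, and the step creates the bowl-shaped bicycle whose convex face controls C7' and C8' in step 13. The selectivity needed is attack at C9 and not at the ring-fusion carbon C8 or the benzylic lactone carbon C7; the primary nature of C9 and a neutral medium without Lewis acid, in which the benzylic C7–O bond should not ionise, secure it. In one operation the connectivity changes from a cyclopropane-fused monolactone to the complete dioxabicyclo[3.3.0]octane skeleton with both aryl groups and all carbons in place.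

Step 13
Reactants: 25 enol ether lactone
Product: 26 (3R,3aS,6S,6aR)-3-ArG-6-ArS-tetrahydro-1H,3H-furo[3,4-c]furan-1-one
Conditions: H2 (5 bar), 5% Rh/Al2O3, EtOAc, 25 °C
Reagents that add atoms: none
Why: Heterogeneous syn hydrogenation of a 2-aryl-4,5-dihydrofuran-3-carboxylate: both hydrogens are delivered to C7' and C8' from the convex face (the face of H8), since only this gives the cis-fused bicycle, so H7', H8' and H8 end up syn and ring S endo; Rh is preferred to Pd to spare the benzylic C–O bonds.

Step 14
Reactants: 26 furofuranone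
Product: 27 {(2S,3S,4S)-2-ArS-4-[(R)-hydroxy(ArG)methyl]oxolan-3-yl}methanol
Conditions: LiBH4, THF, 0 to 25 °C; aq NH4Cl
Reagents that add atoms: none
Why: Lactone-to-diol reduction by LiBH4, mild towards aryl silyl ethers; hydride addition should outpace enolisation, so C8' (α to the carbonyl, β to O2) is not epimerised.

Step 15
Reactants: 27 diol
Product: 29 (7R,8S,7'S,8'S)-tetrasilyl ether of 30, i.e. (1R,3aS,4S,6aS)-1-ArG-4-ArS-tetrahydro-1H,3H-furo[3,4-c]furan, via primary methanesulfonate 28 (not isolated)
Conditions: MsCl (1.15 equiv), pyridine, DMAP (cat.), CH2Cl2, −10 to 25 °C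
Reagents that add atoms: none
Why: Selective sulfonylation of the primary alcohol and 5-exo-tet displacement by the neighbouring benzylic hydroxyl (cycloetherification) closes ring A with retention at C7 because the C7–O bond is not broken; should C7 ionise it would re-close to the exo aryl, which is the one wanted, and C7' is inert in the basic medium.

Step 16
Reactants: 29 tetrasilyl ether
Product: 30 target CNP0317965.1
Conditions: nBu4NF, AcOH (1:1), THF, 0 to 25 °C
Reagents that add atoms: none
Why: Fluoride cleaves the two aryl TIPS and two alkyl TBS ethers in one operation; buffering with AcOH keeps the medium near neutral, so that acid-induced epimerisation at C7' and base-induced quinone methide chemistry at C7'' are both avoided.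

## Compound list

1 | vanillin | COc1cc(C=O)ccc1O | starting material
2 | chlorotriisopropylsilane | CC(C)[Si](Cl)(C(C)C)C(C)C | starting material
3 | 3-methoxy-4-(triisopropylsilyloxy)benzaldehyde | COc1cc(C=O)ccc1O[Si](C(C)C)(C(C)C)C(C)C | intermediate
4 | vinylmagnesium bromide | C=C[Mg]Br | starting material
5 | racemic 1-[3-methoxy-4-(triisopropylsilyloxy)phenyl]prop-2-en-1-ol | COc1cc(C(O)C=C)ccc1O[Si](C(C)C)(C(C)C)C(C)C | intermediate
6 | vinyl acetate | CC(=O)OC=C | starting material
7 | (1R)-1-[3-methoxy-4-(triisopropylsilyloxy)phenyl]prop-2-en-1-yl acetate | C=C[C@@H](OC(C)=O)c1ccc(O[Si](C(C)C)(C(C)C)C(C)C)c(OC)c1 | intermediate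
8 | syringaldehyde | COc1cc(C=O)cc(OC)c1O | starting material
9 | 3,5-dimethoxy-4-(triisopropylsilyloxy)benzaldehyde | COc1cc(C=O)cc(OC)c1O[Si](C(C)C)(C(C)C)C(C)C | intermediate
10 | methyl syringate (methyl 4-hydroxy-3,5-dimethoxybenzoate) | COC(=O)c1cc(OC)c(O)c(OC)c1 | starting material
11 | (4S)-4-benzyl-3-(chloroacetyl)-1,3-oxazolidin-2-one | O=C(CCl)N1[C@@H](Cc2ccccc2)COC1=O | starting material
12 | methyl 4-{2-[(4S)-4-benzyl-2-oxo-1,3-oxazolidin-3-yl]-2-oxoethoxy}-3,5-dimethoxybenzoate | COC(=O)c1cc(OC)c(OCC(=O)N2[C@@H](Cc3ccccc3)COC2=O)c(OC)c1 | intermediate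
13 | dibutylboron Z-enolate of 12 | CCCCB(CCCC)O/C(=C\Oc1c(OC)cc(C(=O)OC)cc1OC)N1[C@@H](Cc2ccccc2)COC1=O | intermediate (not isolated)
14 | (2S,3R) syn aldol adduct of 12 and 9 | COC(=O)c1cc(OC)c(O[C@H](C(=O)N2[C@@H](Cc3ccccc3)COC2=O)[C@H](O)c2cc(OC)c(O[Si](C(C)C)(C(C)C)C(C)C)c(OC)c2)c(OC)c1 | intermediate
15 | methyl 4-{[(1R,2R)-1,3-dihydroxy-1-ArT-propan-2-yl]oxy}-3,5-dimethoxybenzoate | COC(=O)c1cc(OC)c(O[C@H](CO)[C@H](O)c2cc(OC)c(O[Si](C(C)C)(C(C)C)C(C)C)c(OC)c2)c(OC)c1 | intermediate
16 | tert-butyldimethylsilyl trifluoromethanesulfonate | CC(C)(C)[Si](C)(C)OS(=O)(=O)C(F)(F)F | starting material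
17 | methyl 4-{[(1R,2R)-1,3-bis(tert-butyldimethylsilyloxy)-1-ArT-propan-2-yl]oxy}-3,5-dimethoxybenzoate | COC(=O)c1cc(OC)c(O[C@H](CO[Si](C)(C)C(C)(C)C)[C@H](O[Si](C)(C)C(C)(C)C)c2cc(OC)c(O[Si](C(C)C)(C(C)C)C(C)C)c(OC)c2)c(OC)c1 | intermediate
18 | trimethyltin hydroxide | C[Sn](C)(C)O | starting material
19 | 4-{[(1R,2R)-1,3-bis(tert-butyldimethylsilyloxy)-1-ArT-propan-2-yl]oxy}-3,5-dimethoxybenzoic acid | OC(=O)c1cc(OC)c(O[C@H](CO[Si](C)(C)C(C)(C)C)[C@H](O[Si](C)(C)C(C)(C)C)c2cc(OC)c(O[Si](C(C)C)(C(C)C)C(C)C)c(OC)c2)c(OC)c1 | intermediate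
20 | acid chloride of 19 | ClC(=O)c1cc(OC)c(O[C@H](CO[Si](C)(C)C(C)(C)C)[C@H](O[Si](C)(C)C(C)(C)C)c2cc(OC)c(O[Si](C(C)C)(C(C)C)C(C)C)c(OC)c2)c(OC)c1 | intermediate (not isolated)
21 | lithium enolate of 7 | [Li]OC(=C)O[C@H](C=C)c1ccc(O[Si](C(C)C)(C(C)C)C(C)C)c(OC)c1 | intermediate (not isolated)
22 | (1R)-1-ArG-prop-2-en-1-yl 3-ArS-3-oxopropanoate | C=C[C@@H](OC(=O)CC(=O)c1cc(OC)c(O[C@H](CO[Si](C)(C)C(C)(C)C)[C@H](O[Si](C)(C)C(C)(C)C)c2cc(OC)c(O[Si](C(C)C)(C(C)C)C(C)C)c(OC)c2)c(OC)c1)c1ccc(O[Si](C(C)C)(C(C)C)C(C)C)c(OC)c1 | intermediate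
23 | (1S,4R,5R)-4-ArG-1-(ArS-carbonyl)-3-oxabicyclo[3.1.0]hexan-2-one | COc1cc([C@@H]2OC(=O)[C@]3(C(=O)c4cc(OC)c(O[C@H](CO[Si](C)(C)C(C)(C)C)[C@H](O[Si](C)(C)C(C)(C)C)c5cc(OC)c(O[Si](C(C)C)(C(C)C)C(C)C)c(OC)c5)c(OC)c4)[C@H]2C3)ccc1O[Si](C(C)C)(C(C)C)C(C)C | intermediate
24 | sodium enolate of the 5-ArG-4-(iodomethyl)-3-(ArS-carbonyl)oxolan-2-one (C7, C8 as in 23) | COc1cc([C@@H]2OC(=O)C(=C([O-])c3cc(OC)c(O[C@H](CO[Si](C)(C)C(C)(C)C)[C@H](O[Si](C)(C)C(C)(C)C)c4cc(OC)c(O[Si](C(C)C)(C(C)C)C(C)C)c(OC)c4)c(OC)c3)[C@H]2CI)ccc1O[Si](C(C)C)(C(C)C)C(C)C.[Na+] | intermediate (not isolated)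
25 | (3R,3aS)-3-ArG-6-ArS-3a,4-dihydro-1H,3H-furo[3,4-c]furan-1-one | COc1cc([C@@H]2OC(=O)C3=C(c4cc(OC)c(O[C@H](CO[Si](C)(C)C(C)(C)C)[C@H](O[Si](C)(C)C(C)(C)C)c5cc(OC)c(O[Si](C(C)C)(C(C)C)C(C)C)c(OC)c5)c(OC)c4)OC[C@@H]23)ccc1O[Si](C(C)C)(C(C)C)C(C)C | intermediate
26 | (3R,3aS,6S,6aR)-3-ArG-6-ArS-tetrahydro-1H,3H-furo[3,4-c]furan-1-one | COc1cc([C@@H]2OC(=O)[C@@H]3[C@H]2CO[C@@H]3c4cc(OC)c(O[C@H](CO[Si](C)(C)C(C)(C)C)[C@H](O[Si](C)(C)C(C)(C)C)c5cc(OC)c(O[Si](C(C)C)(C(C)C)C(C)C)c(OC)c5)c(OC)c4)ccc1O[Si](C(C)C)(C(C)C)C(C)C | intermediate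
27 | {(2S,3S,4S)-2-ArS-4-[(R)-hydroxy(ArG)methyl]oxolan-3-yl}methanol | COc1cc([C@H](O)[C@@H]2CO[C@H](c3cc(OC)c(O[C@H](CO[Si](C)(C)C(C)(C)C)[C@H](O[Si](C)(C)C(C)(C)C)c4cc(OC)c(O[Si](C(C)C)(C(C)C)C(C)C)c(OC)c4)c(OC)c3)[C@@H]2CO)ccc1O[Si](C(C)C)(C(C)C)C(C)C | intermediate
28 | primary methanesulfonate of 27 | COc1cc([C@H](O)[C@@H]2CO[C@H](c3cc(OC)c(O[C@H](CO[Si](C)(C)C(C)(C)C)[C@H](O[Si](C)(C)C(C)(C)C)c4cc(OC)c(O[Si](C(C)C)(C(C)C)C(C)C)c(OC)c4)c(OC)c3)[C@@H]2COS(C)(=O)=O)ccc1O[Si](C(C)C)(C(C)C)C(C)C | intermediate (not isolated)
29 | (7R,8S,7'S,8'S)-tetrasilyl ether of the target (two aryl TIPS, two alkyl TBS) | COc1cc([C@@H]2OC[C@@H]3[C@H]2CO[C@@H]3c4cc(OC)c(O[C@H](CO[Si](C)(C)C(C)(C)C)[C@H](O[Si](C)(C)C(C)(C)C)c5cc(OC)c(O[Si](C(C)C)(C(C)C)C(C)C)c(OC)c5)c(OC)c4)ccc1O[Si](C(C)C)(C(C)C)C(C)C | intermediate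
30 | CNP0317965.1, (7R,8S,7'S,8'S,7''R,8''R) | COc1cc([C@@H]2OC[C@@H]3[C@H]2CO[C@@H]3c2cc(OC)c(O[C@H](CO)[C@H](O)c3cc(OC)c(O)c(OC)c3)c(OC)c2)ccc1O | target

## Step count, longest linear sequence and risks

Total: 16 steps. Longest linear sequence: 12 steps (steps 5 to 16, from 10). The vanillin branch (steps 1 to 3) and aldehyde 9 (step 4) join at steps 10 and 6.

Step 12 (key step). The most likely failure is that iodide or adventitious acid acts at the benzylic lactone carbon C7 instead of at C9. This would open the lactone or scramble C7, because the electron-rich aryl group stabilises a cation there. The second concern is that the open enolate mostly re-closes at carbon, so that net ring expansion is slow at temperatures the aryl silyl ethers tolerate. Fallback: starting from 23, the cyclopropane is opened stoichiometrically with MgBr2·OEt2 in CH2Cl2/Et2O to give the bromomethyl β-keto lactone F1, isolated as its enol. Ag2CO3 in MeCN then abstracts bromide so that the hard enol oxygen closes ring B, and the route is rejoined at 25. This separates C–C cleavage from C–O formation and replaces the catalytic shuttle by a halophile-driven closure.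

Step 13. The tetrasubstituted C7'=C8' bond is a push–pull alkene and may be saturated only slowly. Prolonged exposure invites hydrogenolysis of the benzylic C7–O1 lactone bond or, after saturation, of C7'–O2, and migration of the double bond towards C8. Fallback: starting from 25, the lactone is reduced first with iBu2AlH in CH2Cl2 at −78 to 0 °C to the enol ether diol F2, in which the alkene is no longer deactivated. Hydrogenation of this electron-rich enol ether (Pd/C or Rh/Al2O3, EtOAc with a trace of Et3N) should occur anti to the large C8 substituent and give 27 directly, by-passing 26.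

Step 11. The allylic, benzylic ester may ionise in AcOH and be lost by solvolysis or allylic transposition. The ester-tethered radical closes slowly, so α-acetoxylation or oligomerisation may compete, and the primary TBS ether may be partly cleaved. Fallback: starting from 22, diazo transfer with 4-acetamidobenzenesulfonyl azide and Et3N in MeCN gives the α-diazo β-keto ester F3. Rh2(OAc)4 or Cu(acac)2 in CH2Cl2 or toluene then effects intramolecular carbenoid cyclopropanation under neutral conditions and returns 23.

Step 10. Acylation may occur at oxygen or twice at carbon, and enolate 21 may undergo Ireland–Claisen rearrangement or self-condensation if the mixture warms before the acid chloride is consumed. Fallback: starting from 7 and 19, acetate 7 is cleaved with iBu2AlH at −78 °C to the (R)-allylic alcohol F4, and 19 is condensed with Meldrum's acid (carbodiimide, DMAP, CH2Cl2) to the acyl Meldrum's acid F5. Heating F5 with F4 in toluene at 80 °C generates the acylketene, which the alcohol traps without any enolate, giving 22.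

## Further compounds

F1 | step 12 | 5-ArG-4-(bromomethyl)-3-(ArS-carbonyl)oxolan-2-one (C7, C8 as in 23; enolised at C8') | COc1cc([C@@H]2OC(=O)C(C(=O)c3cc(OC)c(O[C@H](CO[Si](C)(C)C(C)(C)C)[C@H](O[Si](C)(C)C(C)(C)C)c4cc(OC)c(O[Si](C(C)C)(C(C)C)C(C)C)c(OC)c4)c(OC)c3)[C@H]2CBr)ccc1O[Si](C(C)C)(C(C)C)C(C)C
F2 | step 13 | (R)-ArG-[(3S)-5-ArS-4-(hydroxymethyl)-2,3-dihydrofuran-3-yl]methanol | COc1cc([C@H](O)[C@@H]2COC(c3cc(OC)c(O[C@H](CO[Si](C)(C)C(C)(C)C)[C@H](O[Si](C)(C)C(C)(C)C)c4cc(OC)c(O[Si](C(C)C)(C(C)C)C(C)C)c(OC)c4)c(OC)c3)=C2CO)ccc1O[Si](C(C)C)(C(C)C)C(C)C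
F3 | step 11 | (1R)-1-ArG-prop-2-en-1-yl 2-diazo-3-ArS-3-oxopropanoate | C=C[C@@H](OC(=O)C(=[N+]=[N-])C(=O)c1cc(OC)c(O[C@H](CO[Si](C)(C)C(C)(C)C)[C@H](O[Si](C)(C)C(C)(C)C)c2cc(OC)c(O[Si](C(C)C)(C(C)C)C(C)C)c(OC)c2)c(OC)c1)c1ccc(O[Si](C(C)C)(C(C)C)C(C)C)c(OC)c1
F4 | step 10 | (1R)-1-[3-methoxy-4-(triisopropylsilyloxy)phenyl]prop-2-en-1-ol | C=C[C@@H](O)c1ccc(O[Si](C(C)C)(C(C)C)C(C)C)c(OC)c1
F5 | step 10 | 5-(ArS-carbonyl)-2,2-dimethyl-1,3-dioxane-4,6-dione | CC1(C)OC(=O)C(C(=O)c2cc(OC)c(O[C@H](CO[Si](C)(C)C(C)(C)C)[C@H](O[Si](C)(C)C(C)(C)C)c3cc(OC)c(O[Si](C(C)C)(C(C)C)C(C)C)c(OC)c3)c(OC)c2)C(=O)O1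
A1 | alternative 1 | racemic exo,exo furofuran (medioresinol; one enantiomer drawn) | COc1cc([C@H]2OC[C@H]3[C@@H]2CO[C@@H]3c2cc(OC)c(O)c(OC)c2)ccc1O
A2 | alternative 2 | (4S,5R)-5-ArG-3-diazo-4-{[(ArS)methoxy]methyl}oxolan-2-one | COc1cc([C@@H]2OC(=O)C(=[N+]=[N-])[C@H]2COCc3cc(OC)c(O[C@H](CO[Si](C)(C)C(C)(C)C)[C@H](O[Si](C)(C)C(C)(C)C)c4cc(OC)c(O[Si](C(C)C)(C(C)C)C(C)C)c(OC)c4)c(OC)c3)ccc1O[Si](C(C)C)(C(C)C)C(C)C
A3 | alternative 3 | (7R,8S,7'S,8'S)-epi-furofuran with free 4'-phenol and ArG (mono-TIPS ether) | COc1cc([C@@H]2OC[C@@H]3[C@H]2CO[C@@H]3c4cc(OC)c(O)c(OC)c4)ccc1O[Si](C(C)C)(C(C)C)C(C)C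
A4 | alternative 3 | (1R,2S)-1,3-bis(tert-butyldimethylsilyloxy)-1-ArT-propan-2-ol (erythro) | O[C@@H](CO[Si](C)(C)C(C)(C)C)[C@H](O[Si](C)(C)C(C)(C)C)c1cc(OC)c(O[Si](C(C)C)(C(C)C)C(C)C)c(OC)c1
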